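## Structural features

The target is a heliangolide-type germacranolide: a ten-membered carbocycle (C1–C10) with a trans-1,10-epoxide (H on C1, methyl on C10), a Z-trisubstituted C4=C5 alkene, and an α-methylene-γ-butyrolactone (C11=C13H2, C12=O) fused trans across C6–C7 through O6. Two more oxygens are acylated: the allylic O3 as a benzoate, and O8 as a (2S,3S)-2,3-dimethyloxirane-2-carboxylate (epoxyangelate), which adds two stereocentres of its own. C6, C7 and C8 are contiguous (6R,7R,8R; O6 trans to C11, C11 cis to O8). C1 and C10 (1R,10R) share the epoxide, and C3 (3S) is separated from the others by the alkene. The fragile groups are the exocyclic methylene lactone (Michael acceptor), both epoxides (acid), and the allylic benzoate. In every intermediate that still has C1=C10, the cyclodeca-1(10),4-diene is also fragile: it cyclises across the ring with acids or electrophiles and can undergo Cope rearrangement on heating. The real difficulty is a medium ring that resists end-to-end closure, with a Z-alkene inside it and three contiguous stereocentres to be set on a mobile ring. The key step uses the six-carbon arc C1–C6, in which the Z C4=C5 alkene lies between 1,4-related oxygens on C3 and C6. This arc is a carvone-derived cyclohexene whose C1–C6 bond is exchanged for C8–C9 in a [3,3] shift.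

## Logic of the disconnections

34 to 33. The two C–O bonds of the 1,10-epoxide are cut. C1=C10 is the only electron-rich alkene in 33, so the acid-labile epoxide can be made last. This removes two stereocentres. The forward step needs peracid attack on the outer face of the conformer that holds the C10 methyl on the side of C11.

33 to 31 to 29. C11=C13 is cut, then C11–C13. The Michael acceptor is made from the saturated lactone by Mannich reaction and elimination, so 29 carries no electrophilic alkene. The forward step needs enolisation at C11 only; both ester acyl groups of 29 lack α-hydrogens.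

29 to 28 to 27. The benzoyl C–O bond at O3 is cut, then O3–Si. O3 stays a silyl ether while C6 is a ketone, because a free Z-γ-hydroxy enone would close to a hemiketal and lose water to a furan. The forward steps need a desilylation that spares the lactone and the epoxy ester.

27 to 26. The lactone acyl bond O6–C12 is cut, which reveals a γ-hydroxy ester. The forward step needs O8 already acylated, so that only O6 can lactonise, and an ester that does not lactonise earlier (tert-butyl).

26 to 20 and 24. The O8–acyl bond and the C6–H bond are cut together, as a Tishchenko redox pair. The C8 hydroxyl of 20 then does two jobs: it delivers hydride to C6 (1,3-anti, giving 6R) and it takes the acyl group, leaving O6 free. The forward step needs an epoxy aldehyde that survives the samarium catalyst.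

24 to 23 to 22 to 21. The epoxide C–O bonds are cut (asymmetric epoxidation of the Z-allylic alcohol) and the oxidation level is adjusted. The forward steps need the tartrate enantiomer that gives the 2R,3S epoxy alcohol.

20 to 17 and 18. The C7–C11 bond is cut. C7 is α to the C6 ketone, and the C8 alkoxide can hold the enolate in a chelate. The forward step needs attack on the open outer face, anti to C9, and an ester that the C8 alkoxide does not attack.

17 to 15. The C8–O bond is traced back to C8–Si, exchanged with retention. A β-oxygen could not pass through the enolate of the key step, whereas silicon can. The forward step must unmask silicon without acid or electrophile, because the diene tolerates neither; this is why the silicon carries a benzyl group (fluoride, then peroxide) and not a phenyl group, whose unmasking needs an electrophile. It is placed before C7 and C6 are set so that the hydroxyl can direct both.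

15 to 12. In the retro direction C8–C9 is cut and C1–C6 is formed. The ten-membered ring becomes a cyclohexene with two alkenyl groups on adjacent carbons. Ring, E C1=C10 alkene and C8 are all traced to one carbinol stereocentre. The forward step needs the trans-dialkenyl carbinol and an E-vinylsilane.

12 to 6 and 10. The C6–C7 bond (carbinol to vinyl) is cut. The forward step needs 1,2-addition to the enone on the face away from the neighbouring isopropenyl group.

10 to 7 and 8. The vinyl C–Si bond is cut. The forward step needs mono-lithiation of the distannane.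

6 to 5 to 4 to 3 to 2 to 1. The C6 carbonyl is traced to the ring allylic methylene, the silyl ether to the alcohol, and the 3S carbinol to carvone. The forward steps need an inversion, because hydride reduction of 1 gives the cis alcohol.

## Other disconnections considered

Alternative 1: The cut is C2–C3 together with the O–C1 bond of a bridging isoxazoline. In the forward step the open-chain nitrile oxide A2 adds to its own terminal alkene and gives the isoxazoline-bridged carbocycle A1.
- In favour: one step makes C2–C3, puts oxygen on C1 and leaves a masked carbonyl on C3. The lactone, the C8 oxygen, the C10 carbinol and the Z-alkene are in place before the ring exists.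
- Better than the chosen plan on one point: C6, C7 and C8 are set in open-chain chemistry under reagent control, not on a ten-membered ring.
- Against: the ring closes end to end, with the entropic and transannular cost of a ten-membered ring, and nitrile oxide dimerisation competes unless the solution is very dilute. The facial selectivity at C1 rests only on the neighbouring quaternary C10. After closure the route still needs N–O cleavage, reduction of the C3 ketone to 3S, and epoxide closure with inversion at C1.
- Comparison: the chosen plan gets the Z-alkene from the cyclohexene for nothing and pays no entropy, since the ring is expanded and not cyclised. Alternative 1 must build the Z-trisubstituted alkene stereoselectively in the chain and is much longer in the linear sense. Mechanistically a kinetically controlled dipolar cycloaddition stands against a chair-controlled sigmatropic shift.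

Alternative 2: The cut is the C3=C8 ring-fusion alkene of the hexahydronaphthalene A4, a bond that is absent from the target. In the forward step ozone cleaves it and gives the cyclodecane-3,8-dione A3.
- Equal to the chosen plan: the ten-membered ring arises by opening a bicycle, not by end-to-end closure.
- Better than the chosen plan: the cleavage is very reliable, and C6, C7 and the C1/C10 diol are set on rigid six-membered rings.
- Against: A3 is a saturated 1,6-diketone and is prone to transannular aldol reaction. Neither alkene of the target is present, so the Z C4=C5 alkene must be introduced next to the C3 ketone with control of position and geometry. Both ketones must be told apart and reduced stereoselectively, the lactone must be built from the silyloxyethyl arm, and the epoxide made from the diol.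
- Comparison: the arene precursor is achiral, so absolute configuration needs a separate asymmetric step, whereas carvone supplies it. The redox and functional-group work after ring opening makes the sequence longer than the chosen one.

Alternative 3: The cut is C9–C10. In the forward step SmI2 turns the bromomethyl ketone of A6 into a samarium enolate that adds to the C10 methyl ketone and gives the ten-membered hydroxy ketone A5.
- In favour: samarium-mediated Reformatsky closures of medium rings are an established reaction type, and the trivalent samarium can template the two carbonyls. The lactone, O3, the Z-alkene and the C1 oxygen are all in place.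
- Better than the chosen plan on two points: the epoxide later comes from the C1,C10 diol by displacement, so its configuration does not hang on the face selectivity of a peracid on the ring. No enolate alkylation on the ten-membered ring is needed.
- Equal or better in convergence.
- Against: the closure is end to end and needs high dilution. It creates only C10, whose configuration depends on chelation to the C1 silyloxy group. The β-hydroxy ketone can revert by retro-aldol, C7 becomes epimerisable next to the C8 ketone, and C8 still needs a stereoselective reduction.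
- Comparison: the open-chain precursor with five stereocentres and a Z-trisubstituted alkene is long to make. The chosen plan forms the ring, the E-alkene and C8 in one chair-controlled step from a six-step precursor.

Key step: step 8

Remark: locants C1–C15 used for the ten-membered-ring compounds are those of the target.
Assumption: 7, 8, 18 and 21 are taken as purchasable; hydride reduction of 1 is taken to give the cis alcohol, so the trans alcohol is reached by inversion.

Step 1
Reactants: 1 (R)-carvone
Product: 2 (1R,5R)-cis-carveol
Conditions: NaBH4, CeCl3·7H2O, MeOH, 0 °C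
Reagents that add atoms: none
Why: Luche 1,2-reduction; axial hydride attack on the half-chair with equatorial isopropenyl should give mainly the cis (1R) allylic alcohol.

Step 2
Reactants: 2 (1R,5R)-cis-carveol
Product: 3 (1S,5R)-trans-carveyl 4-nitrobenzoate
Conditions: 4-nitrobenzoic acid, PPh3, DIAD, THF, 0 → 25 °C
Reagents that add atoms: 4-nitrobenzoic acid, O=C(O)c1ccc(cc1)[N+](=O)[O-]
Why: Mitsunobu reaction; SN2 displacement of the activated oxygen by the carboxylate inverts C1 to S, and SN2' attack is disfavoured because the far alkene carbon is fully substituted.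

Step 3
Reactants: 3 (1S,5R)-trans-carveyl 4-nitrobenzoate
Product: 4 (1S,5R)-trans-carveol
Conditions: K2CO3, MeOH, 25 °C
Reagents that add atoms: none
Why: Base-catalysed methanolysis (transesterification) by acyl–oxygen cleavage, so C1 is untouched.

Step 4
Reactants: 4 (1S,5R)-trans-carveol
Product: 5 triisopropyl{[(1S,5R)-2-methyl-5-(prop-1-en-2-yl)cyclohex-2-en-1-yl]oxy}silane
Conditions: TIPSOTf, 2,6-lutidine, CH2Cl2, 0 °C
Reagents that add atoms: triisopropylsilyl trifluoromethanesulfonate, CC(C)[Si](OS(=O)(=O)C(F)(F)F)(C(C)C)C(C)C
Why: Silyl ether formation; the bulky group is chosen to survive chromium oxidation, organolithium, KH and a short fluoride treatment, and to resist transfer to the enolate oxygen in step 8.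

Step 5
Reactants: 5 trans-carveyl triisopropylsilyl ether
Product: 6 (4S,6R)-3-methyl-6-(prop-1-en-2-yl)-4-(triisopropylsilyloxy)cyclohex-2-en-1-one
Conditions: CrO3, 3,5-dimethylpyrazole, CH2Cl2, −20 °C
Reagents that add atoms: chromium trioxide, O=[Cr](=O)=O
Why: Allylic oxidation of the only allylic ring methylene of the trisubstituted alkene to the enone; the other allylic ring carbon is shielded by the silyloxy group, and both stereocentres are untouched.

Step 6
Reactants: 7 (E)-1,2-bis(tributylstannyl)ethene; 8 benzylchlorodimethylsilane
Product: 10 (E)-benzyldimethyl[2-(tributylstannyl)ethenyl]silane, via (E)-2-(tributylstannyl)vinyllithium 9 (not isolated)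
Conditions: n-BuLi (1 equiv), THF, −78 °C; then 8, −78 → 0 °C
Reagents that add atoms: none
Why: Tin–lithium exchange of one stannyl group, then silylation of the vinyllithium at silicon; both events retain the E geometry.

Step 7
Reactants: 10 (E)-benzyldimethyl[2-(tributylstannyl)ethenyl]silane; 6 (4S,6R)-enone
Product: 12 (1R,4S,6R)-1-[(E)-2-(benzyldimethylsilyl)ethenyl]-3-methyl-6-(prop-1-en-2-yl)-4-(triisopropylsilyloxy)cyclohex-2-en-1-ol, via (E)-2-(benzyldimethylsilyl)vinyllithium 11 (not isolated)
Conditions: n-BuLi, THF, −78 °C; then 6, −78 °C; H2O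
Reagents that add atoms: none
Why: Tin–lithium exchange, then 1,2-addition of the vinyllithium to the enone; attack on the carbonyl face away from the adjacent equatorial isopropenyl group should set C1 as R, with the two alkenyl groups trans and the hydroxyl cis to isopropenyl.

Step 8
Reactants: 12 trans-1-(silylvinyl)-6-isopropenylcyclohexenol
Product: 15 (2Z,4S,6E,9R)-9-(benzyldimethylsilyl)-3,7-dimethyl-4-(triisopropylsilyloxy)cyclodeca-2,6-dien-1-one (target numbering: 8-silyl-3-silyloxy-cyclodeca-1(10)E,4Z-dien-6-one, 3S,8R), via potassium alkoxide 13 (not isolated), via potassium dienolate 14 (not isolated)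
Conditions: KH, 18-crown-6, THF, 0 → 25 °C; AcOH, −78 °C
Reagents that add atoms: none
Why: KH deprotonates the tertiary alcohol and 18-crown-6 frees the alkoxide 13, whose oxyanion weakens the C1–C6 bond so that the 1,5-diene Si–CH=CH–C(O−)–CH–C(Me)=CH2 undergoes a concerted [3,3] sigmatropic shift near room temperature (anionic oxy-Cope rearrangement) to the dienolate 14, which is protonated at C7 on quenching. The closest known reaction type is the anionic oxy-Cope ring expansion of trans-1,2-dialkenylcyclohexanols to cyclodec-5-enones, and the silyl group on the bond-forming vinyl terminus is the only extension. The ten-membered ring is closed by four-atom ring expansion and not by end-to-end cyclisation: C8–C9 forms between the two alkenyl termini while the ring bond C1–C6 breaks, so no entropic price is paid for a medium ring. The shift runs through a chair in which both remaining ring bonds of the cyclohexene are pseudo-equatorial, which the trans arrangement of the alkenyl groups allows; this gives the E C1=C10 alkene, and the cyclohexene alkene is carried over unchanged as Z C4=C5. The one new stereocentre, C8, is controlled by the carbinol configuration (1R, itself set by the carvone stereocentre) through the chair: the E-vinylsilane places silicon equatorial and hydrogen axial, which gives 8R, the configuration needed for a retentive C–Si to C–O exchange. The step needs chair over boat and [3,3] shift over alkoxide fragmentation; the first rests on the trans-dialkenyl geometry and the E substituent, the second on the dissociated potassium alkoxide at low temperature. The β-silyl enolate cannot eliminate as a β-alkoxy enolate would, and the bulky silyl ether on O3 should not move to the enolate oxygen.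

Step 9
Reactants: 15 8-silyl cyclodecadienone
Product: 17 (2Z,4S,6E,9R)-9-hydroxy-3,7-dimethyl-4-(triisopropylsilyloxy)cyclodeca-2,6-dien-1-one (target numbering: 8R-hydroxy-6-ketone), via fluorosilane 16 (not isolated)
Conditions: TBAF, THF, 0 °C; then KHCO3, 30% H2O2, MeOH, 0 → 25 °C
Reagents that add atoms: hydrogen peroxide, OO
Why: Tamao–Fleming oxidation; fluoride removes the benzyl group from silicon as toluene, and the C8–Si bond of 16 migrates to peroxide oxygen with retention, so C8 becomes the 8R alcohol. No acid or electrophile is used, so the 1(10),4-diene is not exposed to transannular cyclisation.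

Step 10
Reactants: 17 8-hydroxy-6-ketone; 18 tert-butyl bromoacetate
Product: 20 tert-butyl [(3S,7R,8R)-8-hydroxy-4,10-dimethyl-6-oxo-3-(triisopropylsilyloxy)cyclodeca-1(10)E,4Z-dien-7-yl]acetate, via dilithium dianion 19 (not isolated)
Conditions: LiN(iPr)2 (2.3 equiv), THF, −78 °C; 18, DMPU, −78 → −50 °C; AcOH, −78 °C
Reagents that add atoms: none
Why: Dianion alkylation of a β-hydroxy ketone (Fráter–Seebach type); the C8 alkoxide and the enolate oxygen share lithium in a six-membered chelate, C9 stands out of its plane on the inner face of the ring, and the bromoacetate attacks C7 from the open outer face, anti to C9, which puts C11 cis to O8 (7R). The β-oxide is too poor a leaving group to eliminate, and the tert-butyl ester is not attacked by the C8 alkoxide.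

Step 11
Reactants: 21 angelic acid
Product: 22 (Z)-2-methylbut-2-en-1-ol
Conditions: LiAlH4, Et2O, 0 °C
Reagents that add atoms: none
Why: Hydride reduction of the carboxylic acid to the allylic alcohol; the Z-alkene is not touched.

Step 12
Reactants: 22 (Z)-2-methylbut-2-en-1-ol
Product: 23 [(2R,3S)-2,3-dimethyloxiran-2-yl]methanol
Conditions: Ti(OiPr)4 (cat.), D-(−)-diethyl tartrate (cat.), TBHP, 4 Å molecular sieves, CH2Cl2, −20 °C
Reagents that add atoms: tert-butyl hydroperoxide, CC(C)(C)OO
Why: Sharpless asymmetric epoxidation; the titanium tartrate complex delivers oxygen to one face of the allylic alcohol, and the D-tartrate is the enantiomer that gives the 2R,3S epoxy alcohol (the L-tartrate gives 2S, as it does for simple E-allylic alcohols).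

Step 13
Reactants: 23 (2R,3S)-epoxy alcohol
Product: 24 (2S,3S)-2,3-dimethyloxirane-2-carbaldehyde
Conditions: Dess–Martin periodinane, CH2Cl2, 0 °C
Reagents that add atoms: none
Why: Dess–Martin oxidation of the primary alcohol; the quaternary α-carbon cannot epimerise (the descriptor at C2 changes only through the priority rules).

Step 14
Reactants: 20 8-hydroxy-6-ketone with C7 acetate arm; 24 (2S,3S)-epoxy aldehyde
Product: 26 tert-butyl [(3S,6R,7S,8R)-8-[(2S,3S)-2,3-dimethyloxirane-2-carbonyloxy]-6-hydroxy-4,10-dimethyl-3-(triisopropylsilyloxy)cyclodeca-1(10)E,4Z-dien-7-yl]acetate, via samarium-bound hemiacetal 25 (not isolated)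
Conditions: 24 (4 equiv), SmI2 (0.3 equiv, pre-mixed with PhCHO 0.3 equiv), THF, −10 °C
Reagents that add atoms: none
Why: Evans–Tishchenko reduction; the C8 hydroxyl adds to the aldehyde, and the hemiacetal 25, bound to trivalent samarium, passes its hydride to the C6 carbonyl through a six-membered chair, which gives the 1,3-anti diol monoester. C6 becomes 6R (O6 trans to O8), and the epoxyangelate ends on O8 in the same operation while O6 stays free. Pre-mixing SmI2 with PhCHO leaves no divalent samarium to open the epoxide.

Step 15
Reactants: 26 6-hydroxy tert-butyl ester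
Product: 27 6,12-lactone (trans-fused, C11 = CH2) of the (3S,6R,7R,8R)-8-epoxyangeloyloxy-3-(triisopropylsilyloxy)cyclodeca-1(10)E,4Z-diene
Conditions: TFA, CH2Cl2, 0 °C
Reagents that add atoms: none
Why: Acid-induced loss of the tert-butyl group and γ-lactonisation; O8 is already acylated, so only the 6,12-lactone can form, and C6 keeps its configuration because the acyl C–O bond is the one made.

Step 16
Reactants: 27 3-silyloxy lactone
Product: 28 3-hydroxy lactone (3S)
Conditions: TBAF, AcOH, THF, 25 °C
Reagents that add atoms: none
Why: Buffered fluoride cleavage of the silyl ether; C6 is now an ester carbon, so the free Z-γ-hydroxyl can no longer close onto a C6 carbonyl.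

Step 17
Reactants: 28 3-hydroxy lactone
Product: 29 3-benzoyloxy lactone (3S)
Conditions: BzCl, pyridine, DMAP (cat.), CH2Cl2, 0 → 25 °C
Reagents that add atoms: benzoyl chloride, O=C(Cl)c1ccccc1
Why: Acylation of the secondary allylic alcohol under nucleophilic catalysis; no stereocentre is involved.

Step 18
Reactants: 29 3-benzoyloxy lactone
Product: 31 11-(dimethylaminomethyl) lactone (C11 epimers, configuration of no consequence), via lithium lactone enolate 30 (not isolated)
Conditions: LiN(iPr)2, THF, −78 °C; CH2=NMe2 I, −78 → 0 °C
Reagents that add atoms: N,N-dimethylmethyleneiminium iodide (Eschenmoser's salt), C=[N+](C)C.[I-]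
Why: Mannich reaction of the lactone enolate; the benzoate and the epoxyangelate have no α-hydrogen, so C11 is the only carbon deprotonated at −78 °C.

Step 19
Reactants: 31 Mannich base
Product: 33 α-methylene lactone (C11=C13), via trimethylammonium iodide 32 (not isolated)
Conditions: MeI, THF, 25 °C; aq. NaHCO3, 25 °C
Reagents that add atoms: none
Why: N-Methylation, then base-induced β-elimination (E1cB) of trimethylamine from the ammonium salt; mild bicarbonate spares the esters and the new Michael acceptor.

Step 20
Reactants: 33 α-methylene lactone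
Product: 34 (1R,3S,4Z,6R,7R,8R,10R)-3-benzoyloxy-1,10-epoxy-8-[(2S,3S)-2,3-dimethyloxirane-2-carbonyloxy]germacra-4,11(13)-dien-12,6-olide (CNP0324463.3)
Conditions: mCPBA, CH2Cl2, 0 °C
Reagents that add atoms: 3-chloroperbenzoic acid, O=C(OO)c1cccc(Cl)c1
Why: Prilezhaev epoxidation; C1=C10 is the only electron-rich alkene (C4=C5 has two allylic acyloxy groups, C11=C13 is conjugated to the lactone). Attack on the outer face of the conformer that holds the C10 methyl on the β-face should give the trans 1β,10α-epoxide (1R,10R).

Compound list

1 | (R)-carvone | CC1=CC[C@H](CC1=O)C(C)=C | starting material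
2 | (1R,5R)-cis-carveol | C=C(C)[C@@H]1CC=C(C)[C@H](O)C1 | intermediate
3 | (1S,5R)-trans-carveyl 4-nitrobenzoate | C=C(C)[C@@H]1CC=C(C)[C@@H](OC(=O)c2ccc(cc2)[N+](=O)[O-])C1 | intermediate
4 | (1S,5R)-trans-carveol | C=C(C)[C@@H]1CC=C(C)[C@@H](O)C1 | intermediate
5 | triisopropyl{[(1S,5R)-2-methyl-5-(prop-1-en-2-yl)cyclohex-2-en-1-yl]oxy}silane | C=C(C)[C@@H]1CC=C(C)[C@@H](O[Si](C(C)C)(C(C)C)C(C)C)C1 | intermediate
6 | (4S,6R)-3-methyl-6-(prop-1-en-2-yl)-4-(triisopropylsilyloxy)cyclohex-2-en-1-one | C=C(C)[C@@H]1C(=O)C=C(C)[C@@H](O[Si](C(C)C)(C(C)C)C(C)C)C1 | intermediate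
7 | (E)-1,2-bis(tributylstannyl)ethene | CCCC[Sn](CCCC)(CCCC)/C=C/[Sn](CCCC)(CCCC)CCCC | starting material
8 | benzylchlorodimethylsilane | C[Si](C)(Cl)Cc1ccccc1 | starting material
9 | (E)-2-(tributylstannyl)vinyllithium | [Li]/C=C/[Sn](CCCC)(CCCC)CCCC | intermediate (not isolated)
10 | (E)-benzyldimethyl[2-(tributylstannyl)ethenyl]silane | C[Si](C)(Cc1ccccc1)/C=C/[Sn](CCCC)(CCCC)CCCC | intermediate
11 | (E)-2-(benzyldimethylsilyl)vinyllithium | [Li]/C=C/[Si](C)(C)Cc1ccccc1 | intermediate (not isolated)
12 | (1R,4S,6R)-1-[(E)-2-(benzyldimethylsilyl)ethenyl]-3-methyl-6-(prop-1-en-2-yl)-4-(triisopropylsilyloxy)cyclohex-2-en-1-ol | O[C@]1(/C=C/[Si](C)(C)Cc2ccccc2)C=C(C)[C@@H](O[Si](C(C)C)(C(C)C)C(C)C)C[C@@H]1C(C)=C | intermediate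
13 | potassium alkoxide of 12 | [K+].[O-][C@]1(/C=C/[Si](C)(C)Cc2ccccc2)C=C(C)[C@@H](O[Si](C(C)C)(C(C)C)C(C)C)C[C@@H]1C(C)=C | intermediate (not isolated)
14 | potassium dienolate of 15 (O6 cis to C8) | [K+].[O-]/C1=C\[C@H]([Si](C)(C)Cc2ccccc2)C/C(C)=C/C[C@H](O[Si](C(C)C)(C(C)C)C(C)C)/C(C)=C\1 | intermediate (not isolated)
15 | (2Z,4S,6E,9R)-9-(benzyldimethylsilyl)-3,7-dimethyl-4-(triisopropylsilyloxy)cyclodeca-2,6-dien-1-one | O=C1/C=C(/C)[C@@H](O[Si](C(C)C)(C(C)C)C(C)C)C/C=C(\C)C[C@@H]([Si](C)(C)Cc2ccccc2)C1 | intermediate
16 | 8-(fluorodimethylsilyl) analogue of 15 | O=C1/C=C(/C)[C@@H](O[Si](C(C)C)(C(C)C)C(C)C)C/C=C(\C)C[C@@H]([Si](C)(C)F)C1 | intermediate (not isolated)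
17 | (2Z,4S,6E,9R)-9-hydroxy-3,7-dimethyl-4-(triisopropylsilyloxy)cyclodeca-2,6-dien-1-one | O=C1/C=C(/C)[C@@H](O[Si](C(C)C)(C(C)C)C(C)C)C/C=C(\C)C[C@@H](O)C1 | intermediate
18 | tert-butyl bromoacetate | BrCC(=O)OC(C)(C)C | starting material
19 | dilithium alkoxide enolate of 17 | [Li+].[Li+].[O-]/C1=C\[C@H]([O-])C/C(C)=C/C[C@H](O[Si](C(C)C)(C(C)C)C(C)C)/C(C)=C\1 | intermediate (not isolated)
20 | tert-butyl [(3S,7R,8R)-8-hydroxy-4,10-dimethyl-6-oxo-3-(triisopropylsilyloxy)cyclodeca-1(10)E,4Z-dien-7-yl]acetate | O=C1/C=C(/C)[C@@H](O[Si](C(C)C)(C(C)C)C(C)C)C/C=C(\C)C[C@@H](O)[C@H]1CC(=O)OC(C)(C)C | intermediate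
21 | angelic acid, (Z)-2-methylbut-2-enoic acid | C/C=C(/C)C(O)=O | starting material
22 | (Z)-2-methylbut-2-en-1-ol | C/C=C(/C)CO | intermediate
23 | [(2R,3S)-2,3-dimethyloxiran-2-yl]methanol | OC[C@@]1(C)O[C@H]1C | intermediate
24 | (2S,3S)-2,3-dimethyloxirane-2-carbaldehyde | O=C[C@@]1(C)O[C@H]1C | intermediate
25 | O8 hemiacetal of 20 with 24 (hemiacetal carbon undefined) | O=C1/C=C(/C)[C@@H](O[Si](C(C)C)(C(C)C)C(C)C)C/C=C(\C)C[C@@H](OC(O)[C@@]2(C)O[C@H]2C)[C@H]1CC(=O)OC(C)(C)C | intermediate (not isolated)
26 | tert-butyl [(3S,6R,7S,8R)-8-[(2S,3S)-2,3-dimethyloxirane-2-carbonyloxy]-6-hydroxy-4,10-dimethyl-3-(triisopropylsilyloxy)cyclodeca-1(10)E,4Z-dien-7-yl]acetate | O[C@@H]1/C=C(/C)[C@@H](O[Si](C(C)C)(C(C)C)C(C)C)C/C=C(\C)C[C@@H](OC(=O)[C@@]2(C)O[C@H]2C)[C@H]1CC(=O)OC(C)(C)C | intermediate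
27 | (3S,6R,7R,8R)-6,12-lactone with 8-epoxyangeloyloxy and 3-triisopropylsilyloxy groups, C11 = CH2 | C1C(=O)O[C@@H]2/C=C(/C)[C@@H](O[Si](C(C)C)(C(C)C)C(C)C)C/C=C(\C)C[C@@H](OC(=O)[C@@]3(C)O[C@H]3C)[C@@H]12 | intermediate
28 | 3-hydroxy lactone (3S,6R,7R,8R) | C1C(=O)O[C@@H]2/C=C(/C)[C@@H](O)C/C=C(\C)C[C@@H](OC(=O)[C@@]3(C)O[C@H]3C)[C@@H]12 | intermediate
29 | 3-benzoyloxy lactone (3S,6R,7R,8R) | C1C(=O)O[C@@H]2/C=C(/C)[C@@H](OC(=O)c3ccccc3)C/C=C(\C)C[C@@H](OC(=O)[C@@]3(C)O[C@H]3C)[C@@H]12 | intermediate
30 | lithium enolate of 29 (C11=C12) | C1=C([O-])O[C@@H]2/C=C(/C)[C@@H](OC(=O)c3ccccc3)C/C=C(\C)C[C@@H](OC(=O)[C@@]3(C)O[C@H]3C)[C@@H]12.[Li+] | intermediate (not isolated)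
31 | 11-(dimethylaminomethyl) lactone (C11 undefined) | CN(C)CC1C(=O)O[C@@H]2/C=C(/C)[C@@H](OC(=O)c3ccccc3)C/C=C(\C)C[C@@H](OC(=O)[C@@]3(C)O[C@H]3C)[C@@H]12 | intermediate
32 | 11-(trimethylammoniomethyl) lactone iodide | C[N+](C)(C)CC1C(=O)O[C@@H]2/C=C(/C)[C@@H](OC(=O)c3ccccc3)C/C=C(\C)C[C@@H](OC(=O)[C@@]3(C)O[C@H]3C)[C@@H]12.[I-] | intermediate (not isolated)
33 | α-methylene lactone, 1(10)E,4Z-diene (3S,6R,7R,8R) | C=C1C(=O)O[C@@H]2/C=C(/C)[C@@H](OC(=O)c3ccccc3)C/C=C(\C)C[C@@H](OC(=O)[C@@]3(C)O[C@H]3C)[C@@H]12 | intermediate
34 | CNP0324463.3, (1R,3S,4Z,6R,7R,8R,10R)-3-benzoyloxy-1,10-epoxy-8-[(2S,3S)-2,3-dimethyloxirane-2-carbonyloxy]germacra-4,11(13)-dien-12,6-olide | C=C1C(=O)O[C@@H]2/C=C(/C)[C@@H](OC(=O)c3ccccc3)C[C@H]3O[C@]3(C)C[C@@H](OC(=O)[C@@]3(C)O[C@H]3C)[C@@H]12 | target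

Total step count: 20. Longest linear sequence: 16 steps (steps 1–5, 7–10 and 14–20, from 1 to 34).

Least certain steps

Step 8 (key step). The alkoxide may fragment at C1–C6 to an allyl anion and recombine as a formal [1,3] shift. The silyl group on the bond-forming terminus may slow the shift enough for a boat pathway, and with it the Z C1=C10 alkene, to compete. The enolate oxygen, which lies cis to C8, may attack silicon and expel the benzyl group. Fallback: from 6, add CH2=CHMgBr to give the unsubstituted vinyl carbinol F1, which is the exact substrate class of the known ring expansion. Rearrange it with KH and 18-crown-6 and trap the enolate with Me3SiCl as the silyl dienol ether F2. Pd(OAc)2 (Saegusa–Ito) then gives the cross-conjugated trienone F3 with the new C7=C8 alkene. Conjugate borylation at the unhindered C8 (CuCl, NaOtBu, bis(pinacolato)diboron, MeOH) gives the β-boryl ketone F4, and NaBO3 oxidises it to 17, where the route is rejoined. In this fallback C8 is set by outer-face attack on the ring and not by the chair, so it is less secure.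

Step 5. The oxidant may also attack the silyloxy-bearing carbon or the allylic positions of the isopropenyl group, or place oxygen on the tertiary end of the allyl system. Fallback: from 5, epoxidise the ring alkene with mCPBA to the epoxide F5. Open it at the secondary carbon with PhSeNa to the hydroxy selenide F6. Oxidise with H2O2 so that the selenoxide eliminates away from the carbinol and gives the tertiary allylic alcohol F7. Oxidative 1,3-transposition with pyridinium chlorochromate, C5H5NH[CrO3Cl], then gives 6.

Step 9. Fluoride may remove the O3 silyl group, after which the Z-γ-hydroxy enone closes to a hemiketal. The β-hydroxy ketone may open by retro-aldol reaction or dehydrate in the basic peroxide. The benzyl group may transfer to the carbonyl. Fallback: from 15, reduce the ketone first (NaBH4, CeCl3·7H2O) to the allylic alcohol F8; either C6 epimer serves. Carry out the same fluoride and peroxide oxidation on it to obtain the diol F9, which has no aldol pathway. MnO2 then oxidises only the allylic C6 hydroxyl and gives 17.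

Step 10. The C8 alkoxide may lactonise onto the new ester on warming, the aldolate may cleave, or attack may come partly from the wrong face.

Step 14. The hindered, quaternary aldehyde may turn over slowly, its epoxide may be opened by residual divalent samarium, or the acyl group may move from O8 to O6. Fallback: from 20, run the same Tishchenko reduction with methoxyacetaldehyde to the 8-methoxyacetate F10 and lactonise with TFA to F11. Remove the methoxyacetyl group selectively with Yb(OTf)3 in MeOH to the 8-hydroxy lactone F12. Esterify it (2,4,6-trichlorobenzoyl chloride, Et3N, DMAP) with (2S,3S)-2,3-dimethyloxirane-2-carboxylic acid F13, made from 24 with NaClO2, which gives 27.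

Step 20. The peracid may attack the other face of C1=C10 and give the diastereomeric epoxide, or C4=C5 may be oxidised as well. Fallback: replace substrate control by reagent control one stage earlier. Epoxidise 29 with the D-fructose-derived Shi ketone and KHSO5 (the sense that gives R,R epoxides from E-trisubstituted alkenes) to the epoxy lactone F14, which has no Michael acceptor exposed to the basic medium. Carry out the Mannich reaction as in step 18 to F15, then methylation to the ammonium salt F16 and elimination as in step 19, which ends at 34.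

Further compounds

F1 | step 8 | (1R,4S,6R)-1-ethenyl-3-methyl-6-(prop-1-en-2-yl)-4-(triisopropylsilyloxy)cyclohex-2-en-1-ol | O[C@]1(C=C)C=C(C)[C@@H](O[Si](C(C)C)(C(C)C)C(C)C)C[C@@H]1C(C)=C
F2 | step 8 | 6-(trimethylsilyloxy)cyclodeca-1(10)E,4Z,6-triene with 3S silyloxy group (no C8 substituent) | C[Si](C)(C)O/C1=C\CC/C(C)=C/C[C@H](O[Si](C(C)C)(C(C)C)C(C)C)/C(C)=C\1
F3 | step 8 | (3S)-cyclodeca-1(10)E,4Z,7-trien-6-one (C7=C8 geometry undefined) | O=C1C=CC/C(C)=C/C[C@H](O[Si](C(C)C)(C(C)C)C(C)C)/C(C)=C\1
F4 | step 8 | 8-(pinacolatoboryl) analogue of 15 | O=C1/C=C(/C)[C@@H](O[Si](C(C)C)(C(C)C)C(C)C)C/C=C(\C)C[C@@H](B2OC(C)(C)C(C)(C)O2)C1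
F5 | step 5 | ring epoxide of 5 (epoxide configuration undefined) | C=C(C)[C@@H]1CC2OC2(C)[C@@H](O[Si](C(C)C)(C(C)C)C(C)C)C1
F6 | step 5 | β-hydroxy phenyl selenide from F5 | C=C(C)[C@@H]1CC([Se]c2ccccc2)C(C)(O)[C@@H](O[Si](C(C)C)(C(C)C)C(C)C)C1
F7 | step 5 | tertiary allylic alcohol, 1-methyl-4-(prop-1-en-2-yl)-6-(triisopropylsilyloxy)cyclohex-2-en-1-ol | C=C(C)[C@@H]1C=CC(C)(O)[C@@H](O[Si](C(C)C)(C(C)C)C(C)C)C1
F8 | step 9 | 6-hydroxy analogue of 15 (C6 undefined) | OC1/C=C(/C)[C@@H](O[Si](C(C)C)(C(C)C)C(C)C)C/C=C(\C)C[C@@H]([Si](C)(C)Cc2ccccc2)C1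
F9 | step 9 | 6,8-diol (C6 undefined, 8R) | OC1/C=C(/C)[C@@H](O[Si](C(C)C)(C(C)C)C(C)C)C/C=C(\C)C[C@@H](O)C1
F10 | step 14 | 8-O-methoxyacetyl analogue of 26 | O[C@@H]1/C=C(/C)[C@@H](O[Si](C(C)C)(C(C)C)C(C)C)C/C=C(\C)C[C@@H](OC(=O)COC)[C@H]1CC(=O)OC(C)(C)C
F11 | step 14 | 8-O-methoxyacetyl analogue of 27 | C1C(=O)O[C@@H]2/C=C(/C)[C@@H](O[Si](C(C)C)(C(C)C)C(C)C)C/C=C(\C)C[C@@H](OC(=O)COC)[C@@H]12
F12 | step 14 | 8-hydroxy-6,12-lactone with 3-silyloxy group | C1C(=O)O[C@@H]2/C=C(/C)[C@@H](O[Si](C(C)C)(C(C)C)C(C)C)C/C=C(\C)C[C@@H](O)[C@@H]12
F13 | step 14 | (2S,3S)-2,3-dimethyloxirane-2-carboxylic acid | OC(=O)[C@@]1(C)O[C@H]1C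
F14 | step 20 | (1R,10R)-1,10-epoxide of 29 | C1C(=O)O[C@@H]2/C=C(/C)[C@@H](OC(=O)c3ccccc3)C[C@H]3O[C@]3(C)C[C@@H](OC(=O)[C@@]3(C)O[C@H]3C)[C@@H]12
F15 | step 20 | 11-(dimethylaminomethyl) derivative of F14 | CN(C)CC1C(=O)O[C@@H]2/C=C(/C)[C@@H](OC(=O)c3ccccc3)C[C@H]3O[C@]3(C)C[C@@H](OC(=O)[C@@]3(C)O[C@H]3C)[C@@H]12
F16 | step 20 | trimethylammonium iodide of F15 | C[N+](C)(C)CC1C(=O)O[C@@H]2/C=C(/C)[C@@H](OC(=O)c3ccccc3)C[C@H]3O[C@]3(C)C[C@@H](OC(=O)[C@@]3(C)O[C@H]3C)[C@@H]12.[I-]
A1 | alternative 1 | isoxazoline-bridged ten-membered carbocycle | C/C1=C/[C@H]2OC(=O)C[C@@H]2[C@H](O[Si](C)(C)C(C)(C)C)C[C@@](C)(O[Si](CC)(CC)CC)[C@@H]3CC1=NO3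
A2 | alternative 1 | open-chain nitrile oxide with terminal C1=C2 alkene | [O-][N+]#C/C(C)=C\[C@H]1OC(=O)C[C@@H]1[C@H](O[Si](C)(C)C(C)(C)C)C[C@@](C)(O[Si](CC)(CC)CC)C=C
A3 | alternative 2 | cyclodecane-3,8-dione with C1,C10 acetonide | C[C@H]1C[C@@H](O[Si](C)(C)C(C)(C)C)[C@H](CCO[Si](C)(C)C(C)(C)C)C(=O)C[C@@]2(C)OC(C)(C)O[C@H]2CC1=O
A4 | alternative 2 | hexahydronaphthalene with C3=C8 ring-fusion alkene | C[C@H]1C[C@@H](O[Si](C)(C)C(C)(C)C)[C@H](CCO[Si](C)(C)C(C)(C)C)C2=C1C[C@@H]3OC(C)(C)O[C@]3(C)C2
A5 | alternative 3 | ten-membered 10-hydroxy-8-ketone | O=C1C[C@@](C)(O)[C@@H](O[Si](CC)(CC)CC)C[C@H](O[Si](C)(C)C(C)(C)C)/C(C)=C\[C@H]2OC(=O)C[C@H]12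
A6 | alternative 3 | open-chain C8 bromomethyl ketone with C10 methyl ketone | BrCC(=O)[C@H]1CC(=O)O[C@@H]1/C=C(/C)[C@@H](O[Si](C)(C)C(C)(C)C)C[C@H](O[Si](CC)(CC)CC)C(C)=O
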